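Target comes out of substrate that has reacted, so the first thing to ask is how much substrate reacts by 40 min. Substrate may take one reagent to target or two to side product, and reagent may also decompose or condense with itself.

the same everywhere: substrate 0.16 M
- south: reagent 0.088 M; run made earlier
- west: reagent 0.13 M; run made earlier
- flask: reagent 0.176 M; time 40 min

- south (time / min: target / %, substrate / %): 8.00: 17, 83; 15.0: 22, 74; 25.0: 24, 71; 30.0: 27, 70; 40.0: 28, 68
- west (time / min: target / %, substrate / %): 3.00: 11, 88; 6.00: 15, 78; 12.0: 24, 73; 20.0: 30, 66; 40.0: 36, 61

(standard deviation of a reading: 1.5 percentage points)

- steps under discussion: substrate + reagent -> target; substrate + 2 reagent -> side product; reagent -> decomposition product; 2 reagent -> self-condensation product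

1. concentration of target at 40 min, in M
2. concentration of substrate at 40 min, in M
3. concentration of reagent at 40 min, in M

Two chemists differ over this flask. The first sees reagent in excess, 0.176 M against 0.16 M of substrate, and treats the flask as pseudo-first-order. From the first west reading, scaled to this flask's charge, she takes a substrate lifetime of 17.3 min. The 40 min are then 2.31 lifetimes, which leave 0.0159 M of substrate.

The second chemist counts lifetimes as they actually pass, by ln([substrate] charged / [substrate] left). The west run counts 0.416 by 20.0 min, and the equally long stretch after it adds 0.0788, far less, so its reagent is dying. The south run counts 0.386 by 40.0 min, and the west run 0.494 by 40.0 min.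

If reagent dies mainly in pairs, the count grows with the logarithm of the reagent charge. The line through these two runs then gives this flask 0.579, its count of lifetimes. That leaves 0.0897 M of substrate. With the west ratio of target to reacted substrate, 92.3%, it makes 0.0649 M of target.

The forecast takes the second chemist's side, on the ground of “a decay that is largely second order in reagent (self-condensation)”, and gives 0.063 M target, 0.089 M substrate and 0.01 M reagent.

The flask gives 0.0655 M target, 0.0852 M substrate and 0.00883 M reagent, so the forecast stands. The flask's count is 0.630, against the second chemist's 0.579 and the first chemist's 2.31. The first view holds in the opening: at 4.00 min it gives 79.4% substrate, and the flask has 79.6%.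

    substrate + reagent → target (k = 0.380 /M/min)
    substrate + 2 reagent → side product (k = 0.700 /M²/min)
    reagent → decomposition product (k = 2.50 × 10⁻⁵ /min)
    2 reagent → self-condensation product (k = 0.410 /M/min)

At the start the target step uses reagent at 0.42 of the rate of self-condensation. By 40.0 min this flask's reagent stands at 5.02% of its charge.

Read the same flask at 25 min. The south run had reached 88.8% of its 40.0 min count by 25.0 min, so that share of 0.579 leaves about 59.8% substrate. The computed flask holds 57.3% substrate and 0.0592 M target.

The numbers in the tables stem from a simulated flask from invented constants.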